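The O7–S bond and the benzyl ethers at O3 and O4' are cut first, then O1–C2 of ring C. C4a–C4 and C4–C3 are cut last, in one operation, which leaves a ring A iodide, carbon monoxide as C4, and an α-benzyloxy ketone carrying C3, C2 and ring B.
Enabling feature: C4 is a single carbonyl carbon flanked by aromatic C4a and the oxygen-bearing C3. Ring A has the threefold-symmetric 1,3,5-trioxygenation of phloroglucinol, so only one monoiodide exists and the oxygens that become O1 and O5 are interchangeable.
Forward: rings A and B are bought. The iodide (two steps) and the ketone (three steps, convergent) are joined with CO to the open C6–C3–C6 1,3-diketone, and acid then strips the MOM groups and closes ring C through O1–C2. The 7-OH is sulfated and the benzyl groups leave last.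
Stereochemistry: the target has no stereocentre. The C3 centre of the diketone arises racemic, is enolisable, and becomes sp2 on ring closure.

Key step: step 6

Assumption: the target is drawn as the free hydrogen sulfate. Aryl hydrogen sulfates catalyse their own solvolysis, so the sulfate is carried as its sodium salt and the acid form is released only in the last operation, cold and in a water-rich medium.

Step 1
Reactants: 1 phloroglucinol
Product: 2 1,3,5-tris(methoxymethoxy)benzene
Conditions: NaH (3.6 equiv), MOMCl (3.6 equiv), DMF, 0 °C → rt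
Reagents that add atoms: chloromethyl methyl ether (MOMCl), COCCl
Why: Threefold Williamson-type O-alkylation, in which the sodium phenoxides meet the hard oxocarbenium-like electrophile at oxygen rather than at carbon, and the acetal ethers later serve as lithiation directors and as acid-labile masks.

Step 2
Reactants: 2 1,3,5-tris(methoxymethoxy)benzene
Product: 4 2-iodo-1,3,5-tris(methoxymethoxy)benzene, via 2,4,6-tris(methoxymethoxy)phenyllithium 3 (not isolated)
Conditions: n-BuLi (1.1 equiv), THF, 0 °C; then I2, THF, −78 °C → rt
Reagents that add atoms: iodine, II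
Why: Directed ortho-metalation with iodine quench, in which each of the three equivalent ring C–H bonds lies between two coordinating OMOM groups, so one equivalent of base should give one aryllithium and hence only the monoiodide.

Step 3
Reactants: 5 4-bromo-2-methoxyphenol
Product: 6 1-(benzyloxy)-4-bromo-2-methoxybenzene
Conditions: BnBr, K2CO3, acetone, reflux
Reagents that add atoms: benzyl bromide, BrCc1ccccc1
Why: Williamson ether synthesis at the only acidic hydroxyl, with the aryl bromide inert to carbonate.

Step 4
Reactants: 7 benzyloxyacetyl chloride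
Product: 8 2-(benzyloxy)-N-methoxy-N-methylacetamide
Conditions: MeNH(OMe)·HCl, K2CO3, H2O–EtOAc (two phases), 0 °C → rt
Reagents that add atoms: N,O-dimethylhydroxylamine hydrochloride, CNOC.Cl
Why: Schotten–Baumann acylation of the liberated hydroxylamine, which outruns hydrolysis of the acid chloride in the two-phase system and gives the Weinreb amide.

Step 5
Reactants: 6 1-(benzyloxy)-4-bromo-2-methoxybenzene; 8 2-(benzyloxy)-N-methoxy-N-methylacetamide
Product: 11 2-(benzyloxy)-1-[4-(benzyloxy)-3-methoxyphenyl]ethanone, via arylmagnesium bromide 9 (not isolated), via magnesium hemiaminal chelate 10 (not isolated)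
Conditions: Mg turnings (I2 crystal), THF, reflux; then 8, THF, 0 °C → rt; 1 M HCl, 0 °C
Reagents that add atoms: none
Why: Weinreb ketone synthesis, in which the Grignard reagent adds only once because the five-membered magnesium chelate 10 persists until the acid quench, so no tertiary alcohol can form.

Step 6
Reactants: 4 2-iodo-1,3,5-tris(methoxymethoxy)benzene; 11 2-(benzyloxy)-1-[4-(benzyloxy)-3-methoxyphenyl]ethanone; 12 carbon monoxide
Product: 15 racemic 2-(benzyloxy)-1-[4-(benzyloxy)-3-methoxyphenyl]-3-[2,4,6-tris(methoxymethoxy)phenyl]propane-1,3-dione, via sodium Z-enolate 13 (not isolated), via sodium diketonate 14 (not isolated)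
Conditions: 11 (2.0 equiv, surplus recoverable), NaN(SiMe3)2 (2.0 equiv), THF, 0 °C; then 4, Pd(dba)2 (5 mol%), Xantphos (6 mol%), CO (3 bar), THF–1,4-dioxane, 80 °C; aq. NH4Cl
Reagents that add atoms: none
Why: Zerovalent palladium adds oxidatively to the C–I bond of 4, CO inserts into the crowded aryl–palladium bond to give an aroyl complex of divalent palladium (C4a–C4), enolate 13 replaces iodide, reductive elimination from the carbon-bound enolate makes C4–C3, and surplus 13 then deprotonates the product to the diketonate 14, the thermodynamic sink that is protonated on work-up. The closest known reaction type is the palladium-catalysed carbonylative α-arylation of aryl alkyl ketones with aryl iodides, which gives 1,3-diketones under such conditions. No ring closes in this step, and the one new stereocentre (the carbon that becomes C3) is formed racemic, stays enolisable and turns sp2 in step 7, so nothing has to control it. The first selectivity needed is CO uptake before C–C coupling: the two ortho OMOM groups shield the arylpalladium species against the trisubstituted enolate and speed up migratory insertion by relief of strain, and the wide bite angle of Xantphos and a slight CO overpressure work in the same direction. The second is C- over O-acylation: the α-benzyloxy oxygen and the enolate oxygen chelate sodium in the Z-enolate and leave carbon as the open nucleophilic site, and any enol ester that forms is itself an acyl donor that surplus enolate converts into the stabilised 14. Regiochemistry needs no control, since 4 is the only monoiodide of a threefold-symmetric arene and 11 has a single enolisable position.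

Step 7
Reactants: 15 racemic 2-(benzyloxy)-1-[4-(benzyloxy)-3-methoxyphenyl]-3-[2,4,6-tris(methoxymethoxy)phenyl]propane-1,3-dione
Product: 17 3-(benzyloxy)-2-[4-(benzyloxy)-3-methoxyphenyl]-5,7-dihydroxy-4H-chromen-4-one, via triol diketone 16 (not isolated)
Conditions: HCl (ca. 1.5 M), MeOH–THF, 55 °C
Reagents that add atoms: none
Why: Acid-catalysed acetal exchange with methanol frees the three phenols, and the classical cyclodehydration of a 1-(2-hydroxyaryl)-1,3-diketone (6-exo-trig addition of an ortho hydroxyl to the aroyl carbonyl, then loss of water) closes ring C, either equivalent ortho hydroxyl giving the same chromone while the benzyl ethers survive dilute acid.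

Step 8
Reactants: 17 3-(benzyloxy)-2-[4-(benzyloxy)-3-methoxyphenyl]-5,7-dihydroxy-4H-chromen-4-one
Product: 19 sodium 3-(benzyloxy)-2-[4-(benzyloxy)-3-methoxyphenyl]-5-hydroxy-4-oxo-4H-chromen-7-yl sulfate, via pyridinium sulfate salt 18 (not isolated)
Conditions: SO3·pyridine (1.5 equiv), pyridine, rt; then aq. NaHCO3, evaporation, Sephadex LH-20 (MeOH)
Reagents that add atoms: sulfur trioxide–pyridine complex, [O-]S(=O)(=O)[n+]1ccccc1; sodium hydrogen carbonate, [Na+].OC([O-])=O
Why: O-sulfation of a phenol with an amine–SO3 complex, in which the 7-OH is the more acidic and open of the two free hydroxyls while the 5-OH is held in a hydrogen bond to the C4 carbonyl, and the swap of pyridinium for sodium removes an amine that would retard benzyl ether hydrogenolysis on palladium.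

Step 9
Reactants: 19 sodium 3-(benzyloxy)-2-[4-(benzyloxy)-3-methoxyphenyl]-5-hydroxy-4-oxo-4H-chromen-7-yl sulfate
Product: 21 target, via the target's sodium salt 20 (not isolated)
Conditions: H2 (1 atm), 10% Pd/C, MeOH–THF–H2O, rt; filtration; Dowex 50WX8 (H+ form), H2O–MeOH, 0 °C; freeze-drying
Reagents that add atoms: none
Why: Catalytic hydrogenolysis of benzyl ethers leaves aryl sulfate salts, the aryl methyl ether and the conjugated pyranone untouched at atmospheric pressure, and cation exchange on a sulfonic acid resin in a cold water-rich medium, where solvolysis of the acid form is slow, then gives the hydrogen sulfate.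

Compound list
1 | phloroglucinol (benzene-1,3,5-triol) | Oc1cc(O)cc(O)c1 | starting material
2 | 1,3,5-tris(methoxymethoxy)benzene | COCOc1cc(OCOC)cc(OCOC)c1 | intermediate
3 | 2,4,6-tris(methoxymethoxy)phenyllithium | [Li]c1c(OCOC)cc(OCOC)cc1OCOC | intermediate
4 | 2-iodo-1,3,5-tris(methoxymethoxy)benzene | COCOc1cc(OCOC)c(I)c(OCOC)c1 | intermediate
5 | 4-bromo-2-methoxyphenol | COc1cc(Br)ccc1O | starting material
6 | 1-(benzyloxy)-4-bromo-2-methoxybenzene | COc1cc(Br)ccc1OCc1ccccc1 | intermediate
7 | benzyloxyacetyl chloride | O=C(Cl)COCc1ccccc1 | starting material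
8 | 2-(benzyloxy)-N-methoxy-N-methylacetamide | CON(C)C(=O)COCc1ccccc1 | intermediate
9 | [4-(benzyloxy)-3-methoxyphenyl]magnesium bromide | COc1cc([Mg]Br)ccc1OCc1ccccc1 | intermediate
10 | bromomagnesium alkoxide of the tetrahedral adduct of 9 and 8 (racemic, chelated through the N-methoxy oxygen) | COc1cc(C(O[Mg]Br)(COCc2ccccc2)N(C)OC)ccc1OCc1ccccc1 | intermediate
11 | 2-(benzyloxy)-1-[4-(benzyloxy)-3-methoxyphenyl]ethanone | COc1cc(C(=O)COCc2ccccc2)ccc1OCc1ccccc1 | intermediate
12 | carbon monoxide | [C-]#[O+] | starting material
13 | sodium (Z)-2-(benzyloxy)-1-[4-(benzyloxy)-3-methoxyphenyl]ethen-1-olate | COc1cc(/C([O-])=C/OCc2ccccc2)ccc1OCc1ccccc1.[Na+] | intermediate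
14 | sodium enolate of 15 (delocalised diketonate, one resonance form drawn) | COCOc1cc(OCOC)c(C(=O)C(OCc2ccccc2)=C([O-])c2ccc(OCc3ccccc3)c(OC)c2)c(OCOC)c1.[Na+] | intermediate
15 | 2-(benzyloxy)-1-[4-(benzyloxy)-3-methoxyphenyl]-3-[2,4,6-tris(methoxymethoxy)phenyl]propane-1,3-dione (racemic, enolisable) | COCOc1cc(OCOC)c(C(=O)C(OCc2ccccc2)C(=O)c2ccc(OCc3ccccc3)c(OC)c2)c(OCOC)c1 | intermediate
16 | 2-(benzyloxy)-1-[4-(benzyloxy)-3-methoxyphenyl]-3-(2,4,6-trihydroxyphenyl)propane-1,3-dione (racemic, enolisable) | COc1cc(C(=O)C(OCc2ccccc2)C(=O)c2c(O)cc(O)cc2O)ccc1OCc1ccccc1 | intermediate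
17 | 3-(benzyloxy)-2-[4-(benzyloxy)-3-methoxyphenyl]-5,7-dihydroxy-4H-chromen-4-one (3,4'-di-O-benzylisorhamnetin) | COc1cc(-c2oc3cc(O)cc(O)c3c(=O)c2OCc2ccccc2)ccc1OCc1ccccc1 | intermediate
18 | pyridinium 3-(benzyloxy)-2-[4-(benzyloxy)-3-methoxyphenyl]-5-hydroxy-4-oxo-4H-chromen-7-yl sulfate | COc1cc(-c2oc3cc(OS(=O)(=O)[O-])cc(O)c3c(=O)c2OCc2ccccc2)ccc1OCc1ccccc1.c1cc[nH+]cc1 | intermediate
19 | sodium 3-(benzyloxy)-2-[4-(benzyloxy)-3-methoxyphenyl]-5-hydroxy-4-oxo-4H-chromen-7-yl sulfate | COc1cc(-c2oc3cc(OS(=O)(=O)[O-])cc(O)c3c(=O)c2OCc2ccccc2)ccc1OCc1ccccc1.[Na+] | intermediate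
20 | sodium 3,5-dihydroxy-2-(4-hydroxy-3-methoxyphenyl)-4-oxo-4H-chromen-7-yl sulfate | COc1cc(-c2oc3cc(OS(=O)(=O)[O-])cc(O)c3c(=O)c2O)ccc1O.[Na+] | intermediate
21 | 3,5-dihydroxy-2-(4-hydroxy-3-methoxyphenyl)-4-oxo-4H-chromen-7-yl hydrogen sulfate | COc1cc(-c2oc3cc(OS(=O)(=O)O)cc(O)c3c(=O)c2O)ccc1O | target

Total step count: 9
Longest linear sequence: 6 steps (1, 2, 6, 7, 8, 9). The branches 3, 5 and 4, 5 reach step 6 after the same number of steps.

Steps most likely to fail

Step 6. The catalytic cycle may stall at the crowded aroylpalladium stage. Hydrodeiodination, coupling without CO uptake, acylation at the enolate oxygen, or thermal decay of the enolate at 80 °C could then take over.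
- The fallback replaces catalysis by an aldol addition and an oxidation, so C4 comes from DMF. It sets out from 2 and 11 and comes back at 15.
- The aryllithium 3, made from 2 as in step 2, is quenched with DMF and then acetic acid to give 2,4,6-tris(methoxymethoxy)benzaldehyde F1.
- Ketone 11 is deprotonated with LiN(SiMe3)2 in THF at −78 °C to its lithium Z-enolate F2.
- F2 adds to F1 and, after an acetic acid quench at −78 °C, should give 2-(benzyloxy)-1-[4-(benzyloxy)-3-methoxyphenyl]-3-hydroxy-3-[2,4,6-tris(methoxymethoxy)phenyl]propan-1-one F3 as a mixture of racemic diastereomers.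
- Dess–Martin oxidation in CH2Cl2 converts all isomers into 15, so the stereochemical course of the aldol step is irrelevant. An aldehyde is also less demanding sterically than an acyl transfer and has no O- versus C-acylation problem.

Step 9. Debenzylation of a poorly soluble salt may be sluggish. Forcing it may saturate the C2–C3 double bond, and the sulfate may be lost by solvolysis while the benzyl groups are still being removed.
- The fallback removes the benzyl groups before sulfur is introduced and relays the protection through acetates, which leave under basic conditions that sulfate salts tolerate. It sets out from 17 and comes back at 20.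
- Hydrogenolysis of 17 (H2, Pd/C, THF–MeOH) gives isorhamnetin F4.
- Ac2O in pyridine gives isorhamnetin 3,5,7,4'-tetraacetate F5.
- Thiophenol and imidazole in N-methylpyrrolidone at 0 °C cleave the most electrophilic ester, the one at O7, a known regioselective deacylation of peracylated flavonoids. This gives isorhamnetin 3,5,4'-triacetate F6.
- SO3·pyridine followed by NaHCO3, as in step 8, gives the 3,5,4'-tri-O-acetyl derivative of the target as its sodium salt F7.
- Ammonia in methanol at 0 °C under argon removes the three acetates and gives 20, which passes through the resin as in step 9.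

Step 8. Sulfation may stop short or go on to the 5-OH, and the polar salt may shed its sulfate group during purification.
- The fallback installs the sulfate as a neutral, chromatographable diester and unmasks it reductively. It sets out from 17 and comes back at 19.
- Treating 17 with 2,2,2-trichloroethyl chlorosulfate, Et3N and DMAP in THF gives 3-(benzyloxy)-2-[4-(benzyloxy)-3-methoxyphenyl]-5-hydroxy-4-oxo-4H-chromen-7-yl 2,2,2-trichloroethyl sulfate F8. This can be separated on silica from unreacted or doubly derivatised material.
- Zn dust and HCO2NH4 in MeOH at rt trigger reductive fragmentation of the trichloroethyl group. This gives ammonium 3-(benzyloxy)-2-[4-(benzyloxy)-3-methoxyphenyl]-5-hydroxy-4-oxo-4H-chromen-7-yl sulfate F9.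
- One equivalent of NaHCO3 followed by evaporation exchanges ammonium for sodium and gives 19.

Further compounds
F1 | step 6 | 2,4,6-tris(methoxymethoxy)benzaldehyde | COCOc1cc(OCOC)c(C=O)c(OCOC)c1
F2 | step 6 | lithium (Z)-2-(benzyloxy)-1-[4-(benzyloxy)-3-methoxyphenyl]ethen-1-olate | COc1cc(/C([O-])=C/OCc2ccccc2)ccc1OCc1ccccc1.[Li+]
F3 | step 6 | 2-(benzyloxy)-1-[4-(benzyloxy)-3-methoxyphenyl]-3-hydroxy-3-[2,4,6-tris(methoxymethoxy)phenyl]propan-1-one (racemic, mixture of diastereomers) | COCOc1cc(OCOC)c(C(O)C(OCc2ccccc2)C(=O)c2ccc(OCc3ccccc3)c(OC)c2)c(OCOC)c1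
F4 | step 9 | isorhamnetin | COc1cc(-c2oc3cc(O)cc(O)c3c(=O)c2O)ccc1O
F5 | step 9 | isorhamnetin 3,5,7,4'-tetraacetate | COc1cc(-c2oc3cc(OC(C)=O)cc(OC(C)=O)c3c(=O)c2OC(C)=O)ccc1OC(C)=O
F6 | step 9 | isorhamnetin 3,5,4'-triacetate (free 7-OH) | COc1cc(-c2oc3cc(O)cc(OC(C)=O)c3c(=O)c2OC(C)=O)ccc1OC(C)=O
F7 | step 9 | sodium salt of the 3,5,4'-tri-O-acetyl derivative of the target | COc1cc(-c2oc3cc(OS(=O)(=O)[O-])cc(OC(C)=O)c3c(=O)c2OC(C)=O)ccc1OC(C)=O.[Na+]
F8 | step 8 | 3-(benzyloxy)-2-[4-(benzyloxy)-3-methoxyphenyl]-5-hydroxy-4-oxo-4H-chromen-7-yl 2,2,2-trichloroethyl sulfate | COc1cc(-c2oc3cc(OS(=O)(=O)OCC(Cl)(Cl)Cl)cc(O)c3c(=O)c2OCc2ccccc2)ccc1OCc1ccccc1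
F9 | step 8 | ammonium 3-(benzyloxy)-2-[4-(benzyloxy)-3-methoxyphenyl]-5-hydroxy-4-oxo-4H-chromen-7-yl sulfate | COc1cc(-c2oc3cc(OS(=O)(=O)[O-])cc(O)c3c(=O)c2OCc2ccccc2)ccc1OCc1ccccc1.[NH4+]
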